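**Retrosynthetic overview**
1. Ring C is opened at O1–C2: the flavone comes from acid cyclodehydration of a 1-(2,6-dihydroxyaryl)-2-methoxy-1,3-diketone, itself freed from four benzyl ethers.
2. The diketone is cut at both bonds of C4 (C4a–C4 and C4–C3): C4 is carbon monoxide, ring A arrives as aryl iodide 6, and C3 (with its OMe), C2 and ring B arrive as the ω-methoxyacetophenone 16.
3. Feature used: C4 is a lone carbonyl carbon between C4a of ring A and the methoxy-bearing C3, and ring A is mirror-symmetric about the C4a···C7 axis (O at C5 and C8a, OMe at C6 and C8), so either phenol may close ring C.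
4. Iodide 6 comes from 1,2,3-trimethoxybenzene (4,6-dibromide, diol, dibenzyl ether, iodide); ketone 16 comes from 3,4-bis(benzyloxy)benzaldehyde (phenol, methyl ether, bromide, aryllithium plus the Weinreb amide of methoxyacetic acid).
5. Ring order: rings A and B are carried from the starting materials; ring C (the pyranone) is the only ring formed, in the last step.

Key step: step 10

Remark on the chemistry: a Friedel–Crafts methoxyacetylation of the ring-B ether is avoided, because methoxyacetyl chloride loses CO under Lewis acids to give a methoxymethyl cation and the Lewis acid would also cleave benzyl ethers. The ketone is therefore made from an aryllithium and a Weinreb amide. The ring-A resorcinol is benzylated before iodination so that no free, easily oxidised iodoresorcinol is handled.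

Step 1
Reactants: 1 1,2,3-trimethoxybenzene
Product: 2 1,5-dibromo-2,3,4-trimethoxybenzene
Conditions: NBS (2.1 equiv), MeCN, 0 → 40 °C, dark
Reagents that add atoms: N-bromosuccinimide, O=C1CCC(=O)N1Br
Why: Electrophilic aromatic bromination, in which C4 and C6 are each ortho to one outer methoxy group and para to the other while C5 is meta to both and para only to the twisted central methoxy group, so two equivalents of NBS should give the mirror-symmetric 4,6-dibromide.

Step 2
Reactants: 2 1,5-dibromo-2,3,4-trimethoxybenzene
Product: 4 4,5,6-trimethoxybenzene-1,3-diol, via bis(pinacol boronate) 3 (not isolated)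
Conditions: B2pin2 (2.5 equiv), Pd(dppf)Cl2 (5 mol %), KOAc, 1,4-dioxane, 90 °C; then 30% aq. H2O2, aq. NaOH, THF, 0 °C; dilute HCl, under argon
Reagents that add atoms: hydrogen peroxide, OO (the two hydroxyl oxygens of 4); bis(pinacolato)diboron, CC1(C)OB(OC1(C)C)B1OC(C)(C)C(C)(C)O1 (boryl groups of intermediate 3 only)
Why: Miyaura borylation of both aryl bromides followed by ipso oxidation of the two C–B bonds with alkaline peroxide (1,2-aryl shift in the boronate) should place each hydroxyl exactly where a bromine stood.

Step 3
Reactants: 4 4,5,6-trimethoxybenzene-1,3-diol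
Product: 5 1,5-bis(benzyloxy)-2,3,4-trimethoxybenzene
Conditions: BnBr (2.4 equiv), K2CO3, DMF, rt → 50 °C, under argon
Reagents that add atoms: benzyl bromide, BrCc1ccccc1
Why: Williamson O-alkylation of both phenoxides in a polar aprotic solvent, where O-benzylation is favoured over C-benzylation.

Step 4
Reactants: 5 1,5-bis(benzyloxy)-2,3,4-trimethoxybenzene
Product: 6 1,3-bis(benzyloxy)-2-iodo-4,5,6-trimethoxybenzene
Conditions: NIS (1.1 equiv), TFA (cat.), MeCN, 0 °C → rt, dark
Reagents that add atoms: N-iodosuccinimide, O=C1CCC(=O)N1I
Why: Electrophilic aromatic iodination with acid-activated NIS at the only C–H of the pentaalkoxybenzene ring, which is ortho to both benzyloxy groups and para to the central methoxy group, while the unactivated benzyl phenyl rings should stay untouched.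

Step 5
Reactants: 7 3,4-bis(benzyloxy)benzaldehyde
Product: 9 3,4-bis(benzyloxy)phenol, via 3,4-bis(benzyloxy)phenyl formate 8 (not isolated)
Conditions: mCPBA, CH2Cl2, 0 °C → rt; then K2CO3 (cat.), MeOH, rt
Reagents that add atoms: meta-chloroperoxybenzoic acid, O=C(OO)c1cccc(Cl)c1
Why: Baeyer–Villiger (Dakin-type) oxidation in which the electron-rich aryl group migrates in preference to hydride to give the aryl formate, which mild methanolysis cleaves to the phenol.

Step 6
Reactants: 9 3,4-bis(benzyloxy)phenol
Product: 10 1,2-bis(benzyloxy)-4-methoxybenzene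
Conditions: MeI, K2CO3, acetone, reflux
Reagents that add atoms: iodomethane, CI
Why: Williamson methylation of the phenoxide, with no other nucleophilic site in the molecule.

Step 7
Reactants: 10 1,2-bis(benzyloxy)-4-methoxybenzene
Product: 11 1,2-bis(benzyloxy)-4-bromo-5-methoxybenzene
Conditions: NBS (1.05 equiv), MeCN, 0 °C, dark
Reagents that add atoms: N-bromosuccinimide, O=C1CCC(=O)N1Br
Why: Electrophilic aromatic bromination at the position ortho to the methoxy group and para to a benzyloxy group, as in the 5-bromination of 1,2,4-trialkoxybenzenes, since the other two C–H positions are either flanked by two alkoxy groups or activated by one ortho oxygen only.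

Step 8
Reactants: 12 methoxyacetyl chloride
Product: 13 N,2-dimethoxy-N-methylacetamide
Conditions: MeNHOMe·HCl, Et3N (2.2 equiv), CH2Cl2, 0 °C → rt
Reagents that add atoms: N,O-dimethylhydroxylamine hydrochloride, CNOC.Cl
Why: N-Acylation of the hydroxylamine by the acid chloride (Weinreb amide formation) is fast and needs no activation.

Step 9
Reactants: 11 1,2-bis(benzyloxy)-4-bromo-5-methoxybenzene; 13 N,2-dimethoxy-N-methylacetamide
Product: 16 1-[4,5-bis(benzyloxy)-2-methoxyphenyl]-2-methoxyethan-1-one, via aryllithium 14 (not isolated), via lithium hemiaminal adduct 15 (not isolated)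
Conditions: n-BuLi (1.05 equiv), THF, −78 °C; then 13, −78 → 0 °C; aq. NH4Cl
Reagents that add atoms: n-butyllithium, [Li]CCCC (lithium of intermediates 14 and 15 only)
Why: Bromine–lithium exchange at −78 °C is faster than benzylic deprotonation, and the aryllithium should add only once to the Weinreb amide because the chelated tetrahedral adduct persists until the aqueous quench (Weinreb ketone synthesis).

Step 10
Reactants: 6 1,3-bis(benzyloxy)-2-iodo-4,5,6-trimethoxybenzene; 16 1-[4,5-bis(benzyloxy)-2-methoxyphenyl]-2-methoxyethan-1-one; 17 carbon monoxide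
Product: 20 1-[2,6-bis(benzyloxy)-3,4,5-trimethoxyphenyl]-3-[4,5-bis(benzyloxy)-2-methoxyphenyl]-2-methoxypropane-1,3-dione (racemic), via sodium enolate 18 (not isolated), via sodium diketonate 19 (not isolated)
Conditions: 16 (2.0 equiv), NaN(SiMe3)2 (2.0 equiv), THF, −78 → 0 °C; then 6, Pd(dba)2 (5 mol %), Xantphos (6 mol %), CO (2 bar), THF–1,4-dioxane, 80 °C; aq. NH4Cl
Reagents that add atoms: carbon monoxide (compound 17), [C-]#[O+]; sodium bis(trimethylsilyl)amide, [Na+].C[Si](C)(C)[N-][Si](C)(C)C (sodium of intermediates 18 and 19 only)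
Why: Zerovalent palladium carrying Xantphos adds oxidatively to the C–I bond of 6, carbon monoxide inserts into the crowded aryl–palladium bond to give the 2,6-bis(benzyloxy)-3,4,5-trimethoxybenzoyl–palladium iodide (this sets C4a–C4), the sodium enolate 18 replaces iodide, and C–C reductive elimination from the carbon-bound enolate sets C4–C3 and returns zerovalent palladium. The closest known reaction is the palladium-catalysed carbonylative α-arylation of aryl alkyl ketones with aryl iodides under CO to give 1,3-diketones. No ring is closed in this step; the pyranone is closed in step 12. The one new stereocentre, the methoxy-bearing carbon between the two carbonyl groups, forms racemic and uncontrolled, which is harmless because it is enolisable and becomes the sp2 carbon C3 of the flavone. Carbonylative coupling must win over direct α-arylation and C-acylation over O-acylation: the two ortho benzyloxy groups should speed up CO insertion and slow down direct aryl–enolate reductive elimination, the CO pressure keeps the aroyl complex populated, and the wide bite angle of Xantphos favours reductive elimination from the carbon-bound enolate. A second acylation is not expected, because the more acidic diketone is deprotonated at once by the second equivalent of 18 and stays as the sodium diketonate 19 until the quench.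

Step 11
Reactants: 20 1-[2,6-bis(benzyloxy)-3,4,5-trimethoxyphenyl]-3-[4,5-bis(benzyloxy)-2-methoxyphenyl]-2-methoxypropane-1,3-dione
Product: 21 1-(2,6-dihydroxy-3,4,5-trimethoxyphenyl)-3-(4,5-dihydroxy-2-methoxyphenyl)-2-methoxypropane-1,3-dione (racemic)
Conditions: H2 (1 atm), 10% Pd/C, EtOAc–MeOH, rt; filtered and concentrated under argon, used crude
Reagents that add atoms: none
Why: Heterogeneous catalytic hydrogenolysis of the four benzylic C–O bonds under mild conditions, under which aryl ketones, methyl ethers and the α-methoxy group should persist.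

Step 12
Reactants: 21 1-(2,6-dihydroxy-3,4,5-trimethoxyphenyl)-3-(4,5-dihydroxy-2-methoxyphenyl)-2-methoxypropane-1,3-dione
Product: 23 5,4',5'-trihydroxy-3,6,7,8,2'-pentamethoxyflavone, via 2-hydroxyflavanone hemiketal 22 (not isolated)
Conditions: conc. HCl (cat.), MeOH, 60 °C, under argon
Reagents that add atoms: none
Why: Acid-catalysed cyclodehydration of an o-hydroxyaryl 1,3-diketone (the closing step of a Baker–Venkataraman-type flavone synthesis), in which either of the two equivalent ring-A phenols adds to the ring-B carbonyl in a 6-exo-trig hemiketalisation and loss of water gives the aromatic pyranone, the other phenol remaining as the hydrogen-bonded 5-OH.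

**Compound list**
1 | 1,2,3-trimethoxybenzene | COc1cccc(OC)c1OC | starting material
2 | 1,5-dibromo-2,3,4-trimethoxybenzene | COc1c(Br)cc(Br)c(OC)c1OC | intermediate
3 | 2,2'-(4,5,6-trimethoxy-1,3-phenylene)bis(4,4,5,5-tetramethyl-1,3,2-dioxaborolane) | COc1c(B2OC(C)(C)C(C)(C)O2)cc(B2OC(C)(C)C(C)(C)O2)c(OC)c1OC | intermediate (not isolated)
4 | 4,5,6-trimethoxybenzene-1,3-diol | COc1c(O)cc(O)c(OC)c1OC | intermediate
5 | 1,5-bis(benzyloxy)-2,3,4-trimethoxybenzene | COc1c(OCc2ccccc2)cc(OCc2ccccc2)c(OC)c1OC | intermediate
6 | 1,3-bis(benzyloxy)-2-iodo-4,5,6-trimethoxybenzene | COc1c(OC)c(OCc2ccccc2)c(I)c(OCc2ccccc2)c1OC | intermediate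
7 | 3,4-bis(benzyloxy)benzaldehyde | O=Cc1ccc(OCc2ccccc2)c(OCc2ccccc2)c1 | starting material
8 | 3,4-bis(benzyloxy)phenyl formate | O=COc1ccc(OCc2ccccc2)c(OCc2ccccc2)c1 | intermediate (not isolated)
9 | 3,4-bis(benzyloxy)phenol | Oc1ccc(OCc2ccccc2)c(OCc2ccccc2)c1 | intermediate
10 | 1,2-bis(benzyloxy)-4-methoxybenzene | COc1ccc(OCc2ccccc2)c(OCc2ccccc2)c1 | intermediate
11 | 1,2-bis(benzyloxy)-4-bromo-5-methoxybenzene | COc1cc(OCc2ccccc2)c(OCc2ccccc2)cc1Br | intermediate
12 | methoxyacetyl chloride | COCC(=O)Cl | starting material
13 | N,2-dimethoxy-N-methylacetamide | COCC(=O)N(C)OC | intermediate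
14 | [4,5-bis(benzyloxy)-2-methoxyphenyl]lithium | [Li]c1cc(OCc2ccccc2)c(OCc2ccccc2)cc1OC | intermediate (not isolated)
15 | lithium 1-[4,5-bis(benzyloxy)-2-methoxyphenyl]-2-methoxy-1-[methoxy(methyl)amino]ethan-1-olate (racemic) | [Li]OC(COC)(N(C)OC)c1cc(OCc2ccccc2)c(OCc2ccccc2)cc1OC | intermediate (not isolated)
16 | 1-[4,5-bis(benzyloxy)-2-methoxyphenyl]-2-methoxyethan-1-one | COCC(=O)c1cc(OCc2ccccc2)c(OCc2ccccc2)cc1OC | intermediate
17 | carbon monoxide | [C-]#[O+] | starting material
18 | sodium (Z)-1-[4,5-bis(benzyloxy)-2-methoxyphenyl]-2-methoxyethen-1-olate (chelated Z geometry expected, without consequence) | [Na+].[O-]/C(=C\OC)c1cc(OCc2ccccc2)c(OCc2ccccc2)cc1OC | intermediate (not isolated)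
19 | sodium enolate of diketone 20 (delocalised, drawn as one resonance form, geometry undefined) | [Na+].[O-]C(=C(OC)C(=O)c1c(OCc2ccccc2)c(OC)c(OC)c(OC)c1OCc1ccccc1)c1cc(OCc2ccccc2)c(OCc2ccccc2)cc1OC | intermediate (not isolated)
20 | 1-[2,6-bis(benzyloxy)-3,4,5-trimethoxyphenyl]-3-[4,5-bis(benzyloxy)-2-methoxyphenyl]-2-methoxypropane-1,3-dione (racemic, enolisable centre) | COC(C(=O)c1c(OCc2ccccc2)c(OC)c(OC)c(OC)c1OCc1ccccc1)C(=O)c1cc(OCc2ccccc2)c(OCc2ccccc2)cc1OC | intermediate
21 | 1-(2,6-dihydroxy-3,4,5-trimethoxyphenyl)-3-(4,5-dihydroxy-2-methoxyphenyl)-2-methoxypropane-1,3-dione (racemic) | COC(C(=O)c1c(O)c(OC)c(OC)c(OC)c1O)C(=O)c1cc(O)c(O)cc1OC | intermediate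
22 | 2-(4,5-dihydroxy-2-methoxyphenyl)-2,5-dihydroxy-3,6,7,8-tetramethoxy-2,3-dihydro-4H-chromen-4-one (racemic, mixture of diastereomers) | COC1C(=O)c2c(O)c(OC)c(OC)c(OC)c2OC1(O)c1cc(O)c(O)cc1OC | intermediate (not isolated)
23 | 5,4',5'-trihydroxy-3,6,7,8,2'-pentamethoxyflavone (no stereocentre) | COc1cc(O)c(O)cc1-c1oc2c(OC)c(OC)c(OC)c(O)c2c(=O)c1OC | target

**Totals**
Total step count: 12.
Longest linear sequence: 7 steps (steps 1, 2, 3, 4, 10, 11, 12; the ring-B branch 5, 6, 7, 9, 10, 11, 12 is equally long).

**Steps most likely to fail**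

Step 10. The hindered aroyl–palladium may acylate the enolate on oxygen, C–C reductive elimination at the substituted α-carbon may be too slow so that the catalyst decays, or the iodide may be reduced. The fallback builds the same two bonds by classical acylation, setting out from iodide 6 and ketone 16 and coming back at diketone 20. Iodine–magnesium exchange on 6 with i-PrMgCl·LiCl in THF at −20 °C should give [2,6-bis(benzyloxy)-3,4,5-trimethoxyphenyl]magnesium chloride F1, which is quenched with CO2 to give 2,6-bis(benzyloxy)-3,4,5-trimethoxybenzoic acid F2. Oxalyl chloride with catalytic DMF in CH2Cl2 converts this into 2,6-bis(benzyloxy)-3,4,5-trimethoxybenzoyl chloride F3. Ketone 16 is then C-acylated with F3 under soft enolisation (MgBr2·OEt2, i-Pr2NEt, CH2Cl2, rt), where the magnesium chelate of the product drives acylation at carbon, to give 20.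

Step 2. The second borylation may stall, the electron-rich boronate may protodeboronate, or the resorcinol may be degraded oxidatively by alkaline peroxide. The fallback never frees the resorcinol; it sets out from 1 and comes back at dibenzyl ether 5, replacing steps 1 to 3. Double iodination of 1 (NIS, 2.2 equiv, cat. TFA, MeCN) should give 1,5-diiodo-2,3,4-trimethoxybenzene F4 by the same directing effects as in step 1. An Ullmann-type C–O coupling of F4 with benzyl alcohol (CuI, 3,4,7,8-tetramethyl-1,10-phenanthroline, Cs2CO3, toluene, 110 °C) then installs both benzyloxy groups directly to give 5.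

Step 4. Substitution at the crowded position between two benzyloxy groups may be sluggish, with competing acid-promoted loss of a benzyl group or oxidative dealkylation of the pentaalkoxybenzene. The fallback moves the iodination to the far more reactive free resorcinol under non-acidic conditions; it sets out from diol 4 and comes back at iodide 6. Treatment of 4 with I2 and NaHCO3 in THF–H2O at 0 °C under argon should give 2-iodo-4,5,6-trimethoxybenzene-1,3-diol F5, which is benzylated at once (BnBr, K2CO3, DMF) to give 6.

Further compounds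
F1 | step 10 | [2,6-bis(benzyloxy)-3,4,5-trimethoxyphenyl]magnesium chloride | COc1c(OC)c(OCc2ccccc2)c([Mg]Cl)c(OCc2ccccc2)c1OC
F2 | step 10 | 2,6-bis(benzyloxy)-3,4,5-trimethoxybenzoic acid | COc1c(OC)c(OCc2ccccc2)c(C(=O)O)c(OCc2ccccc2)c1OC
F3 | step 10 | 2,6-bis(benzyloxy)-3,4,5-trimethoxybenzoyl chloride | COc1c(OC)c(OCc2ccccc2)c(C(Cl)=O)c(OCc2ccccc2)c1OC
F4 | step 2 | 1,5-diiodo-2,3,4-trimethoxybenzene | COc1c(I)cc(I)c(OC)c1OC
F5 | step 4 | 2-iodo-4,5,6-trimethoxybenzene-1,3-diol | COc1c(OC)c(O)c(I)c(O)c1OC
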